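The target is cut back to a stereocentre-free 3,3''-biflavone, assembled by sp2–sp2 cross-coupling of two bought flavones at C3 and C3''. The key step exploits the fact that in both pyranone rings (ring C of each half) H-2 and H-3 are cis and C2, C3, C3'' and C2'' are all R: this is the outcome of suprafacial H2 addition to each C2=C3 bond. One catalyst-controlled double hydrogenation of the tri-O-benzyl biflavone therefore sets all four stereocentres at once; neutral hydrogenolysis of the benzyl ethers then gives the phenols without touching the epimerisable C3 centres.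

Key step: step 6

Assumption: flavones 1 and 5 are taken as purchasable; the sense of induction of the chiral ligand in step 6 cannot be predicted with confidence, so the ligand antipode that leads to the 2R,3R series is to be fixed by experiment, and biflavone 10 is drawn without a descriptor for its C3–C3'' axis because both rotamers are expected to converge.

Step 1
Reactants: 1 acacetin (5,7-dihydroxy-4'-methoxyflavone)
Product: 2 5,7-di-O-benzylacacetin (5,7-bis(benzyloxy)-4'-methoxyflavone)
Conditions: BnBr (3 equiv), K2CO3 (4 equiv), DMF, 80 °C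
Reagents that add atoms: benzyl bromide, BrCc1ccccc1
Why: Williamson etherification in which the free 7-OH reacts readily and heat plus excess reagent also drive the hydrogen-bonded 5-OH to its ether, so that no acidic phenol remains for the later amide-base step.

Step 2
Reactants: 2 5,7-di-O-benzylacacetin
Product: 4 3-iodo-5,7-bis(benzyloxy)-4'-methoxyflavone, via 3-lithioflavone 3 (not isolated)
Conditions: LDA (1.3 equiv), THF, −78 °C (2 added to the base); then I2 (1.5 equiv), −78 °C to 0 °C
Reagents that add atoms: iodine, II
Why: Carbonyl-directed C3 deprotonation of the flavone followed by iodine quench of the vinyl-lithium; the amide base does not metalate the electron-rich C6 and C8 positions of ring A that an electrophilic iodination would attack, so the halogen should enter at C3 only.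

Step 3
Reactants: 5 apigenin 7,4'-dimethyl ether (5-hydroxy-7,4'-dimethoxyflavone)
Product: 6 5-O-benzyl-7,4'-di-O-methylapigenin (5-benzyloxy-7,4'-dimethoxyflavone)
Conditions: BnBr (1.5 equiv), K2CO3 (2.5 equiv), DMF, 80 °C
Reagents that add atoms: benzyl bromide, BrCc1ccccc1
Why: Williamson etherification of the single, chelated 5-OH under the same forcing conditions as in step 1.

Step 4
Reactants: 6 5-O-benzyl-7,4'-di-O-methylapigenin
Product: 9 5-benzyloxy-7,4'-dimethoxyflavone 3-boronic acid pinacol ester, via 3-lithioflavone 7 (not isolated), via lithium borate complex 8 (not isolated)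
Conditions: LDA (1.3 equiv), THF, −78 °C; iPrOBpin (1.5 equiv), −78 °C to 0 °C; HCl in Et2O (1.3 equiv), 0 °C
Reagents that add atoms: 2-isopropoxy-4,4,5,5-tetramethyl-1,3,2-dioxaborolane, CC(C)OB1OC(C)(C)C(C)(C)O1
Why: Lithiation–borylation in which the C3 vinyl-lithium adds to the borate ester and the ate complex loses isopropoxide on mild acid quench; the boronate is to be used promptly in step 5 to limit protodeboronation.

Step 5
Reactants: 4 3-iodo-5,7-bis(benzyloxy)-4'-methoxyflavone; 9 5-benzyloxy-7,4'-dimethoxyflavone 3-boronic acid pinacol ester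
Product: 10 5,7,5''-tris(benzyloxy)-7'',4',4'''-trimethoxy-3,3''-biflavone (no stereocentres)
Conditions: Pd(OAc)2 (10 mol%), SPhos (20 mol%), K3PO4 (3 equiv), toluene/H2O 10:1, 100 °C
Reagents that add atoms: none
Why: Suzuki–Miyaura cross-coupling in which the bulky, electron-rich dialkylbiarylphosphine lets zerovalent palladium insert into the hindered C3–I bond and then forces reductive elimination to the tetra-ortho-substituted C3–C3'' bond, while the mild phosphate base spares the pyranone rings.

Step 6
Reactants: 10 5,7,5''-tris(benzyloxy)-7'',4',4'''-trimethoxy-3,3''-biflavone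
Product: 13 (2R,3R,2''R,3''R)-5,7,5''-tris(benzyloxy)-7'',4',4'''-trimethoxy-3,3''-biflavanone, via acacetin-half-reduced intermediate 11 (not isolated), via dimethyl-ether-half-reduced intermediate 12 (not isolated)
Conditions: [Rh(nbd)2]BF4 (10 mol%), chiral ferrocenyl bisphosphine carrying a 3,5-bis(trifluoromethyl)phenyl thiourea side arm (11 mol%), H2 (60 bar), CH2Cl2, 40 °C
Reagents that add atoms: none
Why: Proposed new method: the ligand thiourea hydrogen-bonds to the basic C4 carbonyl and so holds the cationic monovalent rhodium dihydride over one face of the adjacent C2=C3 bond; hydride migrates to C2, the resulting C3–Rh bond is cleaved by reductive elimination on the same face, and the cycle repeats at the second chromone through 11 or 12, so that four C–H bonds and no C–C bond are made and no ring is closed. The closest known reaction type is the catalytic asymmetric hydrogenation of flavones, 2-substituted chromones and tetrasubstituted cyclic enones to cis products with chiral rhodium bisphosphine or ruthenium carbene catalysts; a 3,3''-linked bis-chromone with two tetrasubstituted alkenes has not been reduced in this way. Within each ring C the cis relation (H-2/H-3 and H-2''/H-3'') follows from delivery of both hydrogens by the metal to one face, and the R configuration at C2, C3, C3'' and C2'' follows from the ligand choosing the same enantioface of two almost identical chromones. The step needs chemoselectivity for C=C over C=O, arenes and benzyl ethers, face selectivity, and survival of the kinetic cis isomers: the C2=C3 bonds are the only alkenes, each has its own C4 carbonyl as binding handle (kept free of chelation by the 5-O-benzyl groups), and the aprotic, base-free medium avoids enolisation at C3 and retro-oxa-Michael opening. The first addition turns the hindered C3–C3'' axis into a freely rotating sp3–sp2 bond, so both rotamers of 10 should converge, and because the two face choices are independent a wrong one should end mostly in a separable diastereomer and not in the enantiomer.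

Step 7
Reactants: 13 (2R,3R,2''R,3''R)-5,7,5''-tris(benzyloxy)-7'',4',4'''-trimethoxy-3,3''-biflavanone
Product: 14 (2R,3R,2''R,3''R)-5,7,5''-trihydroxy-7'',4',4'''-trimethoxy-3,3''-biflavanone (CNP0184936.2)
Conditions: H2 (1 atm), 10% Pd/C (acid-free), EtOAc, rt
Reagents that add atoms: none
Why: Hydrogenolysis of the three aryl benzyl ethers on palladium in a neutral solvent creates no stereocentre and offers neither acid nor base for enolisation at C3 or C3'', and stopping once debenzylation is complete should protect the benzylic C2–O1 bonds.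

Compound list
1 | acacetin (5,7-dihydroxy-4'-methoxyflavone) | COc1ccc(-c2cc(=O)c3c(O)cc(O)cc3o2)cc1 | starting material
2 | 5,7-di-O-benzylacacetin | COc1ccc(-c2cc(=O)c3c(OCc4ccccc4)cc(OCc4ccccc4)cc3o2)cc1 | intermediate
3 | 3-lithio-5,7-bis(benzyloxy)-4'-methoxyflavone (not isolated) | COc1ccc(-c2oc3cc(OCc4ccccc4)cc(OCc4ccccc4)c3c(=O)c2[Li])cc1 | intermediate
4 | 3-iodo-5,7-bis(benzyloxy)-4'-methoxyflavone | COc1ccc(-c2oc3cc(OCc4ccccc4)cc(OCc4ccccc4)c3c(=O)c2I)cc1 | intermediate
5 | apigenin 7,4'-dimethyl ether (5-hydroxy-7,4'-dimethoxyflavone) | COc1ccc(-c2cc(=O)c3c(O)cc(OC)cc3o2)cc1 | starting material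
6 | 5-O-benzyl-7,4'-di-O-methylapigenin | COc1ccc(-c2cc(=O)c3c(OCc4ccccc4)cc(OC)cc3o2)cc1 | intermediate
7 | 3-lithio-5-benzyloxy-7,4'-dimethoxyflavone (not isolated) | COc1ccc(-c2oc3cc(OC)cc(OCc4ccccc4)c3c(=O)c2[Li])cc1 | intermediate
8 | lithium (flavon-3-yl)(isopropoxy)(pinacolato)borate of 6 (not isolated) | COc1ccc(-c2oc3cc(OC)cc(OCc4ccccc4)c3c(=O)c2[B-]2(OC(C)C)OC(C)(C)C(C)(C)O2)cc1.[Li+] | intermediate
9 | 5-benzyloxy-7,4'-dimethoxyflavone 3-boronic acid pinacol ester | COc1ccc(-c2oc3cc(OC)cc(OCc4ccccc4)c3c(=O)c2B2OC(C)(C)C(C)(C)O2)cc1 | intermediate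
10 | 5,7,5''-tris(benzyloxy)-7'',4',4'''-trimethoxy-3,3''-biflavone | COc1ccc(-c2oc3cc(OCc4ccccc4)cc(OCc4ccccc4)c3c(=O)c2-c2c(-c3ccc(OC)cc3)oc3cc(OC)cc(OCc4ccccc4)c3c2=O)cc1 | intermediate
11 | (2R,3R)-flavanone (acacetin half, cis H-2/H-3) joined at C3 to C3'' of the unreduced dimethyl-ether flavone (not isolated) | COc1ccc([C@@H]2Oc3cc(OCc4ccccc4)cc(OCc4ccccc4)c3C(=O)[C@@H]2c2c(-c3ccc(OC)cc3)oc3cc(OC)cc(OCc4ccccc4)c3c2=O)cc1 | intermediate
12 | (2''R,3''R)-flavanone (dimethyl-ether half, cis H-2''/H-3'') joined at C3'' to C3 of the unreduced acacetin flavone (not isolated) | COc1ccc(-c2oc3cc(OCc4ccccc4)cc(OCc4ccccc4)c3c(=O)c2[C@H]2C(=O)c3c(OCc4ccccc4)cc(OC)cc3O[C@H]2c2ccc(OC)cc2)cc1 | intermediate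
13 | (2R,3R,2''R,3''R)-5,7,5''-tris(benzyloxy)-7'',4',4'''-trimethoxy-3,3''-biflavanone (cis in both rings) | COc1ccc([C@@H]2Oc3cc(OCc4ccccc4)cc(OCc4ccccc4)c3C(=O)[C@@H]2[C@H]2C(=O)c3c(OCc4ccccc4)cc(OC)cc3O[C@H]2c2ccc(OC)cc2)cc1 | intermediate
14 | (2R,3R,2''R,3''R)-5,7,5''-trihydroxy-7'',4',4'''-trimethoxy-3,3''-biflavanone (CNP0184936.2) | COc1ccc([C@@H]2Oc3cc(O)cc(O)c3C(=O)[C@@H]2[C@H]2C(=O)c3c(O)cc(OC)cc3O[C@H]2c2ccc(OC)cc2)cc1 | target

Total step count: 7
Longest linear sequence: 5 steps (steps 1, 2, 5, 6, 7, or equally steps 3, 4, 5, 6, 7)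

Steps most likely to fail

Step 6. The two tetrasubstituted C2=C3 bonds shield each other and may not turn over. The ligand may discriminate the enantiofaces poorly. A rhodium O-enolate may leak the kinetic cis arrangement into the trans series. The fallback gives up catalyst control and sets out from biflavone 10. Hydrogenation over Pd/C (H2, EtOAc/THF, rt) is the classical heterogeneous cis reduction of flavones to flavanones. It should first cleave the benzyl ethers to 5,7,5''-trihydroxy-7'',4',4'''-trimethoxy-3,3''-biflavone F1 and then add H2 to both C2=C3 bonds from the metal surface. This should give 14 together with the (2S,3S,2''S,3''S) enantiomer F2, next to the (2R,3R,2''S,3''S) diastereomer F3 and the (2S,3S,2''R,3''R) diastereomer F4. Chromatography on silica should remove F3 and F4, and preparative HPLC on a chiral stationary phase should separate 14 from F2. The fallback comes back to the route at 14 and replaces steps 6 and 7.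

Step 5. Protodeboronation of the hindered boronate may outrun transmetalation, or reductive elimination to the tetra-ortho-substituted bond may stall. The fallback sets out from 6: lithiation to 7 as in step 4, then transmetalation with ZnCl2 to 3-(chlorozincio)-5-benzyloxy-7,4'-dimethoxyflavone F5. F5 is coupled in the same flask with iodide 4 (Pd2(dba)3, RuPhos, THF, 60 °C, Negishi coupling). The fallback comes back to the route at 10 and bypasses boronate 9.

Step 7. The C3 and C3'' centres may epimerise on the catalyst surface, the benzylic C2–O1 bonds may be opened by hydrogenolysis, or the C4 ketones may be over-reduced. The fallback sets out from 13 and removes the benzyl groups without hydrogen: BCl3 with pentamethylbenzene as cation scavenger in CH2Cl2 at −78 °C, quenched cold with methanol. It comes back to the route at 14 directly and makes no new compound on the way.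

Further compounds
F1 | step 6 | 5,7,5''-trihydroxy-7'',4',4'''-trimethoxy-3,3''-biflavone | COc1ccc(-c2oc3cc(O)cc(O)c3c(=O)c2-c2c(-c3ccc(OC)cc3)oc3cc(OC)cc(O)c3c2=O)cc1
F2 | step 6 | (2S,3S,2''S,3''S)-5,7,5''-trihydroxy-7'',4',4'''-trimethoxy-3,3''-biflavanone (enantiomer of 14) | COc1ccc([C@H]2Oc3cc(O)cc(O)c3C(=O)[C@H]2[C@@H]2C(=O)c3c(O)cc(OC)cc3O[C@@H]2c2ccc(OC)cc2)cc1
F3 | step 6 | (2R,3R,2''S,3''S)-5,7,5''-trihydroxy-7'',4',4'''-trimethoxy-3,3''-biflavanone | COc1ccc([C@@H]2Oc3cc(O)cc(O)c3C(=O)[C@@H]2[C@@H]2C(=O)c3c(O)cc(OC)cc3O[C@@H]2c2ccc(OC)cc2)cc1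
F4 | step 6 | (2S,3S,2''R,3''R)-5,7,5''-trihydroxy-7'',4',4'''-trimethoxy-3,3''-biflavanone | COc1ccc([C@H]2Oc3cc(O)cc(O)c3C(=O)[C@H]2[C@H]2C(=O)c3c(O)cc(OC)cc3O[C@H]2c2ccc(OC)cc2)cc1
F5 | step 5 | 3-(chlorozincio)-5-benzyloxy-7,4'-dimethoxyflavone | COc1ccc(-c2oc3cc(OC)cc(OCc4ccccc4)c3c(=O)c2[Zn]Cl)cc1
F0 | step 7 | none | none
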